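The flavone is cut through ring C. The C4(=O)–C3–C2 chain that joins C4a of ring A to C1′ of ring B carries oxygen at C4 and a heteroatom at C2, which is what a 3,5-diarylisoxazole supplies once its N–O bond is broken. A ring-B nitrile oxide and a ring-A arylacetylene are joined in one [3+2] cycloaddition that forms the C2–C3 bond and the C4–O bond and closes the isoxazole as a latent pyranone. The precursors are the O-benzyl aldoxime of ring B and an ortho-benzyloxy terminal arylalkyne of ring A. One hydrogenolysis/acid operation then opens the heterocycle and closes ring C through O1–C2.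

Key step: step 6

Remark on the chemistry: the target is achiral; the double-bond descriptors given for 7, 8 and 11 belong to groups that do not survive into 12, so no stereochemical control is required.

Step 1
Reactants: 1 2,3,4-trimethoxyphenol
Product: 2 2-hydroxy-3,4,5-trimethoxybenzaldehyde
Conditions: MgCl2 (anhydrous), Et3N, (CH2O)n, MeCN, reflux; 1 M HCl work-up
Reagents that add atoms: paraformaldehyde (as formaldehyde), C=O
Why: Casnati–Skattebøl magnesium-mediated ortho-formylation: the magnesium phenoxide delivers formaldehyde to C6, the only free position ortho to the hydroxyl, and a second formaldehyde oxidises the hydroxymethyl intermediate by hydride transfer, while the methyl ethers are inert.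

Step 2
Reactants: 2 2-hydroxy-3,4,5-trimethoxybenzaldehyde
Product: 3 2-(benzyloxy)-3,4,5-trimethoxybenzaldehyde
Conditions: BnBr, K2CO3, DMF, 60 °C
Reagents that add atoms: benzyl bromide, BrCc1ccccc1
Why: Williamson ether synthesis on the only acidic site of a non-enolisable aldehyde; gentle heating should overcome the hydrogen bond of the phenol to the formyl group.

Step 3
Reactants: 3 2-(benzyloxy)-3,4,5-trimethoxybenzaldehyde
Product: 4 2-(benzyloxy)-1-ethynyl-3,4,5-trimethoxybenzene
Conditions: dimethyl (1-diazo-2-oxopropyl)phosphonate, K2CO3, MeOH–THF, 0 °C to rt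
Reagents that add atoms: dimethyl (1-diazo-2-oxopropyl)phosphonate, CC(=O)C(=[N+]=[N-])P(=O)(OC)OC
Why: Seyferth–Gilbert homologation in the Ohira–Bestmann variant: methanolysis frees the diazomethylphosphonate anion, which adds to the non-enolisable aldehyde, eliminates phosphate and loses N2 with a 1,2-hydrogen shift to give the terminal alkyne, and the aryl ethers tolerate K2CO3 in methanol.

Step 4
Reactants: 5 3-hydroxy-4,5-dimethoxybenzaldehyde
Product: 6 3-(benzyloxy)-4,5-dimethoxybenzaldehyde
Conditions: BnBr, K2CO3, DMF, 50 °C
Reagents that add atoms: benzyl bromide, BrCc1ccccc1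
Why: Williamson ether synthesis; the single phenol is alkylated so that neither N-chlorosuccinimide nor the nitrile oxide later meets a free phenol.

Step 5
Reactants: 6 3-(benzyloxy)-4,5-dimethoxybenzaldehyde
Product: 7 (E)-3-(benzyloxy)-4,5-dimethoxybenzaldehyde oxime
Conditions: NH2OH·HCl, NaOAc, EtOH–H2O, rt
Reagents that add atoms: hydroxylamine hydrochloride, Cl.NO
Why: Oxime condensation of an aromatic aldehyde, which should give the thermodynamically preferred E-aldoxime; the geometry is of no consequence because the C=N–OH unit becomes a nitrile oxide in the next step.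

Step 6
Reactants: 7 (E)-3-(benzyloxy)-4,5-dimethoxybenzaldehyde oxime; 4 2-(benzyloxy)-1-ethynyl-3,4,5-trimethoxybenzene
Product: 10 3-[3-(benzyloxy)-4,5-dimethoxyphenyl]-5-[2-(benzyloxy)-3,4,5-trimethoxyphenyl]isoxazole, via hydroximoyl chloride 8 (not isolated), via nitrile oxide 9 (not isolated)
Conditions: 7 (1.5 equiv), NCS (1.5 equiv), DMF, rt; then 4 (1.0 equiv), Et3N (syringe pump, several hours), DMF, rt to 40 °C
Reagents that add atoms: none
Why: NCS chlorinates the aldoxime carbon to hydroximoyl chloride 8, and slow addition of Et3N removes HCl to release nitrile oxide 9 at low stationary concentration, which adds across the terminal alkyne of 4 in a concerted, asynchronous Huisgen [3+2] cycloaddition. The closest known reaction type is the addition of aryl nitrile oxides to arylacetylenes to give 3,5-diarylisoxazoles. The five-membered isoxazole is closed intermolecularly in a thermally allowed suprafacial 4π+2π process in which the dipole carbon bonds to the alkyne CH (the future C2–C3 bond) and the dipole oxygen to the aryl-bearing alkyne carbon (the future C4–O bond), so both ring bonds arise together. No stereocentre is created. The step needs regioselectivity, oxygen onto the carbon attached to ring A, which the terminal alkyne secures because its unsubstituted carbon carries the larger frontier-orbital coefficient and is the less hindered partner for the aryl-bearing dipole carbon, the ortho-benzyloxy group of ring A further disfavouring the 3,4-isomer. It also needs chemoselectivity over furoxan dimerisation and over ring chlorination, secured by the excess of 7, the slow base addition and by completing the chlorination before the electron-rich alkyne enters the flask.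

Step 7
Reactants: 10 3-[3-(benzyloxy)-4,5-dimethoxyphenyl]-5-[2-(benzyloxy)-3,4,5-trimethoxyphenyl]isoxazole
Product: 12 2-(3-hydroxy-4,5-dimethoxyphenyl)-6,7,8-trimethoxy-4H-chromen-4-one, via enaminone 11 (not isolated)
Conditions: H2 (1–3 atm), 10% Pd/C, EtOAc–EtOH, AcOH (cat.), rt; filter through Celite; then conc. HCl, EtOH, 70 °C
Reagents that add atoms: none
Why: Palladium-catalysed hydrogenolysis should cleave the weak isoxazole N–O bond and both benzyl ethers in one pass (reductive isoxazole opening to a β-enaminone, a vinylogous amide that resists further reduction, with acetic acid buffering any liberated ammonia), and on acidification the ring-A phenol adds to protonated C2 and ammonia is expelled (cyclisation of an o-hydroxyaryl enaminone to a chromone), any diketone formed by competing hydrolysis converging on the same pyranone while HCl in ethanol leaves the aryl methyl ethers intact; the enaminone is not isolated because it may begin to cyclise on handling.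

Compound list
1 | 2,3,4-trimethoxyphenol | COc1ccc(O)c(OC)c1OC | starting material
2 | 2-hydroxy-3,4,5-trimethoxybenzaldehyde | COc1cc(C=O)c(O)c(OC)c1OC | intermediate
3 | 2-(benzyloxy)-3,4,5-trimethoxybenzaldehyde | COc1cc(C=O)c(OCc2ccccc2)c(OC)c1OC | intermediate
4 | 2-(benzyloxy)-1-ethynyl-3,4,5-trimethoxybenzene | C#Cc1cc(OC)c(OC)c(OC)c1OCc1ccccc1 | intermediate
5 | 3-hydroxy-4,5-dimethoxybenzaldehyde | COc1cc(C=O)cc(O)c1OC | starting material
6 | 3-(benzyloxy)-4,5-dimethoxybenzaldehyde | COc1cc(C=O)cc(OCc2ccccc2)c1OC | intermediate
7 | (E)-3-(benzyloxy)-4,5-dimethoxybenzaldehyde oxime | COc1cc(/C=N/O)cc(OCc2ccccc2)c1OC | intermediate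
8 | (Z)-3-(benzyloxy)-N-hydroxy-4,5-dimethoxybenzenecarboximidoyl chloride | COc1cc(/C(Cl)=N/O)cc(OCc2ccccc2)c1OC | intermediate (not isolated)
9 | 3-(benzyloxy)-4,5-dimethoxybenzonitrile oxide | COc1cc(C#[N+][O-])cc(OCc2ccccc2)c1OC | intermediate (not isolated)
10 | 3-[3-(benzyloxy)-4,5-dimethoxyphenyl]-5-[2-(benzyloxy)-3,4,5-trimethoxyphenyl]isoxazole | COc1cc(-c2cc(-c3cc(OC)c(OC)c(OC)c3OCc3ccccc3)on2)cc(OCc2ccccc2)c1OC | intermediate
11 | (Z)-3-amino-3-(3-hydroxy-4,5-dimethoxyphenyl)-1-(2-hydroxy-3,4,5-trimethoxyphenyl)prop-2-en-1-one | N/C(=C\C(=O)c1cc(OC)c(OC)c(OC)c1O)c1cc(OC)c(OC)c(O)c1 | intermediate (not isolated)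
12 | 2-(3-hydroxy-4,5-dimethoxyphenyl)-6,7,8-trimethoxy-4H-chromen-4-one | COc1cc(-c2cc(=O)c3cc(OC)c(OC)c(OC)c3o2)cc(O)c1OC | target

Total step count: 7. Longest linear sequence: 5 steps (steps 1, 2, 3, 6, 7); steps 4 and 5 form the second, two-step branch.

Steps most likely to fail

Step 6. What may go wrong: dimerisation of the nitrile oxide to the furoxan outpacing cycloaddition onto the electron-rich, ortho-substituted alkyne, or erosion of regiocontrol. The fallback sets out from 4 and 6 and returns at 10; it closes the isoxazole by oxime cycloisomerisation instead of cycloaddition. The lithium acetylide of 4 (n-BuLi, THF, −78 °C) is added to aldehyde 6 to give racemic 1-[3-(benzyloxy)-4,5-dimethoxyphenyl]-3-[2-(benzyloxy)-3,4,5-trimethoxyphenyl]prop-2-yn-1-ol F1. MnO2 in CH2Cl2 should oxidise it to 1-[3-(benzyloxy)-4,5-dimethoxyphenyl]-3-[2-(benzyloxy)-3,4,5-trimethoxyphenyl]prop-2-yn-1-one F2. NH2OH·HCl and pyridine in EtOH convert the ketone into 1-[3-(benzyloxy)-4,5-dimethoxyphenyl]-3-[2-(benzyloxy)-3,4,5-trimethoxyphenyl]prop-2-yn-1-one oxime F3, drawn with the hydroxyl on the alkyne side; the other isomer should equilibrate under the cyclisation conditions. Catalytic AuCl3 in CH2Cl2 then effects 5-endo-dig attack of the oxime oxygen on the alkyne carbon attached to ring A and gives 10, the regiochemistry now being fixed by the position of the former carbonyl carbon.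

Step 7. What may go wrong: stalled N–O hydrogenolysis at the hindered, electron-rich diarylisoxazole, over-reduction of the vinylogous amide once conditions are forced, or inhibition of the second debenzylation by liberated ammonia. The fallback sets out from 10 and returns at 11; it avoids hydrogenation altogether. Mo(CO)6 in MeCN–H2O at reflux should cleave only the N–O bond and give (Z)-3-amino-3-[3-(benzyloxy)-4,5-dimethoxyphenyl]-1-[2-(benzyloxy)-3,4,5-trimethoxyphenyl]prop-2-en-1-one F4. BCl3 with pentamethylbenzene as benzyl-cation scavenger (CH2Cl2, −78 °C) then removes both benzyl ethers without touching the methyl ethers and gives 11, which a methanolic HCl quench and warming should cyclise to 12 as in the second half of step 7.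

Step 3. What may go wrong: sluggish addition of the diazophosphonate anion to the electron-rich, ortho-alkoxy aldehyde, leaving unreacted aldehyde under the basic methanolic conditions. The fallback sets out from 3 and returns at 4; it is a Corey–Fuchs sequence. CBr4 and PPh3 in CH2Cl2 at 0 °C should give 2-(benzyloxy)-1-(2,2-dibromoethenyl)-3,4,5-trimethoxybenzene F5. n-BuLi (2 equiv) in THF at −78 °C then effects bromine–lithium exchange and Fritsch–Buttenberg–Wiechell rearrangement to the lithium acetylide, which gives 4 on NH4Cl quench.

Further compounds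
F1 | step 6 | 1-[3-(benzyloxy)-4,5-dimethoxyphenyl]-3-[2-(benzyloxy)-3,4,5-trimethoxyphenyl]prop-2-yn-1-ol (racemic) | OC(C#Cc1cc(OC)c(OC)c(OC)c1OCc1ccccc1)c1cc(OC)c(OC)c(OCc2ccccc2)c1
F2 | step 6 | 1-[3-(benzyloxy)-4,5-dimethoxyphenyl]-3-[2-(benzyloxy)-3,4,5-trimethoxyphenyl]prop-2-yn-1-one | O=C(C#Cc1cc(OC)c(OC)c(OC)c1OCc1ccccc1)c1cc(OC)c(OC)c(OCc2ccccc2)c1
F3 | step 6 | 1-[3-(benzyloxy)-4,5-dimethoxyphenyl]-3-[2-(benzyloxy)-3,4,5-trimethoxyphenyl]prop-2-yn-1-one oxime (hydroxyl syn to the alkyne) | O/N=C(\C#Cc1cc(OC)c(OC)c(OC)c1OCc1ccccc1)c1cc(OC)c(OC)c(OCc2ccccc2)c1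
F4 | step 7 | (Z)-3-amino-3-[3-(benzyloxy)-4,5-dimethoxyphenyl]-1-[2-(benzyloxy)-3,4,5-trimethoxyphenyl]prop-2-en-1-one | N/C(=C\C(=O)c1cc(OC)c(OC)c(OC)c1OCc1ccccc1)c1cc(OC)c(OC)c(OCc2ccccc2)c1
F5 | step 3 | 2-(benzyloxy)-1-(2,2-dibromoethenyl)-3,4,5-trimethoxybenzene | COc1cc(C=C(Br)Br)c(OCc2ccccc2)c(OC)c1OC
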